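A direct plan would cut the aryl–benzofuran bond. Chromanone aryl triflate A1 would be coupled by Suzuki–Miyaura reaction with benzofuran-2-yl pinacol boronate A2 to give chromanone A3. Its ketone would be reduced and dehydrated to the bis-MOM chromene A4, and acid would then free the two phenols.
Its weakest points would be:
- The run-up to both partners. Placing one prenyl group and the leaving group on A1 would take MOM protection, O-allylation, Claisen rearrangement, allyl-to-prenyl cross-metathesis and triflation, and the simple boronate A2 would need annulation, saponification, decarboxylation and borylation. That is nine operations for a single skeletal C–C bond.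
- The Suzuki coupling itself. It would make the most hindered bond of the target late, at a triflate flanked by a prenyl group and a carbonyl, in a race against protodeboronation of the 2-heteroaryl boronate.
- The closing acid cleavage of the MOM ethers, after a ketone reduction/dehydration that builds nothing. Acid would meet an ortho-prenyl phenol and a 2H-chromene, which can cyclise to chromans, hydrate or oligomerise.

**Retrosynthetic overview of the new route**
1. Feature used: the central ring is a resorcinol (O at C7 and C8a, H at C8) whose other three positions C4a, C5 and C6 carry contiguous carbon substituents, and its C5–C2' bond to the benzofuran is flanked on both sides. The ring is therefore built, not decorated.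
2. Cathafuran C ⇐ 5-ethynylchromenol 20 + 4-iodoresorcinol 21 by domino Sonogashira/5-endo-dig closure of the furan ring. The C5–C2' bond is never made: it is the central σ-bond of commercial 1,4-bis(trimethylsilyl)butadiyne.
3. 20 ⇐ salicylaldehyde 16 + isobutenyl Grignard reagent; an ortho-quinone methide/oxa-6π closure forms the pyran ring.
4. 16 ⇐ Diels–Alder benzannulation of the prenylated 1,3-bis(silyloxy)diene 9 (from methyl acetoacetate and prenyl bromide) with diynal 13 (from the butadiyne and DMF). It forms C5–C6 and C4a–C8a and sets all six substituents of the central ring at once.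
5. Ring order: central benzene → pyran → furan. The design has no Claisen/metathesis/triflate sequence, no hindered cross-coupling, no ketone redox detour and no acid at the end (fluoride, then Pd/Cu; the last step is free of protecting groups).

Key step: step 5

Assumption: Cathafuran C has no stereocentre and no configurationally stable axis, so "single enantiomer" is taken to mean the single achiral compound drawn.

**Branch A: diene**

Step 1
Reactants: 1 methyl acetoacetate; 2 1-bromo-3-methylbut-2-ene (prenyl bromide)
Product: 4 methyl 7-methyl-3-oxooct-6-enoate, via sodium lithium dianion of methyl acetoacetate 3 (not isolated)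
Conditions: NaH, THF, 0 °C; n-BuLi, 0 °C; then 2, 0 °C → rt; aq. HCl
Reagents that add atoms: 1-bromo-3-methylbut-2-ene (2), CC(C)=CCBr
Why: Weiler dianion alkylation: the more basic terminal (γ) carbanion of the acetoacetate dianion is alkylated selectively (SN2) by the primary allylic bromide, which places the future C6 prenyl group on the carbon that becomes the diene terminus.

Step 2
Reactants: 4; 5 tert-butyldimethylsilyl trifluoromethanesulfonate
Product: 6 methyl 3-[(tert-butyldimethylsilyl)oxy]-7-methylocta-2,6-dienoate (E/Z mixture at C2=C3, of no consequence)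
Conditions: TBSOTf, Et3N, CH2Cl2, 0 °C → rt
Reagents that add atoms: tert-butyldimethylsilyl trifluoromethanesulfonate (5), CC(C)(C)[Si](C)(C)OS(=O)(=O)C(F)(F)F
Why: Soft enolisation and O-silylation of the β-keto ester give the conjugated silyl enol ether; the robust TBS group placed here ends on the future C7 oxygen and distinguishes it from the C8a oxygen.

Step 3
Reactants: 6; 7 chlorotrimethylsilane
Product: 9 tert-butyl{[(3Z)-1-methoxy-7-methyl-1-[(trimethylsilyl)oxy]octa-1,3,6-trien-3-yl]oxy}dimethylsilane, via lithium dienolate of 6 8 (not isolated)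
Conditions: LDA, THF, −78 °C; then TMSCl, −78 → 0 °C; pentane, filtration under Ar, used crude
Reagents that add atoms: chlorotrimethylsilane (7), C[Si](C)(C)Cl
Why: γ-Deprotonation of the 3-silyloxy enoate and O-silylation of the ester dienolate (Chan-type 1,3-bis(silyloxy)diene synthesis); the (3Z) geometry, with the chain cis to the small OSi group, is the expected one and puts the chain on the outside of the s-cis diene.

**Branch B: dienophile**

Step 4
Reactants: 10 1,4-bis(trimethylsilyl)buta-1,3-diyne; 11 N,N-dimethylformamide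
Product: 13 5-(trimethylsilyl)penta-2,4-diynal, via [4-(trimethylsilyl)buta-1,3-diyn-1-yl]lithium 12 (not isolated)
Conditions: MeLi·LiBr (1.0 equiv), Et2O, rt; then DMF, −78 → 0 °C; inverse quench into ice-cold 1 M HCl/Et2O; used at once as a solution
Reagents that add atoms: N,N-dimethylformamide (11), CN(C)C=O
Why: Selective mono-desilylation of the bis-silyl diyne by attack of MeLi at silicon gives the lithium diynide, which is formylated by DMF; the inverse acidic quench collapses the α-amino alkoxide without letting dimethylamine add to the ynal.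

**Union and endgame**

Step 5
Reactants: 9 diene (1.3–1.5 equiv); 13 diynal
Product: 16 4-[(tert-butyldimethylsilyl)oxy]-2-hydroxy-5-(3-methylbut-2-en-1-yl)-6-[(trimethylsilyl)ethynyl]benzaldehyde, via 4-[(tert-butyldimethylsilyl)oxy]-6-methoxy-3-(3-methylbut-2-en-1-yl)-6-[(trimethylsilyl)oxy]-2-[(trimethylsilyl)ethynyl]cyclohexa-1,4-diene-1-carbaldehyde 14 (not isolated), via 4-[(tert-butyldimethylsilyl)oxy]-5-(3-methylbut-2-en-1-yl)-2-[(trimethylsilyl)oxy]-6-[(trimethylsilyl)ethynyl]benzaldehyde 15 (not isolated)
Conditions: PhMe, 0 → 70 °C (no Lewis acid), until cycloaddition and loss of MeOH are complete; then citric acid, MeOH/THF, 0 °C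
Reagents that add atoms: none
Why: A normal-electron-demand Diels–Alder reaction of the 1-alkoxy-1,3-bis(silyloxy)diene 9 with the aldehyde-conjugated triple bond of 13 should give the 1,4-cyclohexadiene 14, which aromatises by 1,4-elimination of methanol across the ketal carbon and the doubly allylic C–H to the aryl silyl ether 15; mild acid then cleaves only the labile aryl O–SiMe3 group next to the aldehyde. The closest known reaction type is the benzannulation of Chan/Brassard-type 1,3-dioxygenated dienes with acetylenic carbonyl dienophiles to resorcinols and resorcylates. The central benzene ring is closed by an intermolecular [4+2] cycloaddition that forms the C5–C6 and C4a–C8a bonds (chromene numbering), and the four diyne carbons become C4a, C5 and the future furan C2'/C3'. No stereocentre remains, because the two sp3 carbons of 14 are erased on aromatisation. The step needs regioselectivity, which the matched polarisation secures (the nucleophilic, prenyl-bearing diene terminus bonds to the β-carbon of the ynal, so CHO ends next to the new OH and the alkyne next to the prenyl group), and site selectivity for the α,β-triple bond over C=O and the distal triple bond, which the absence of a Lewis acid and the SiMe3 cap secure. The (3Z) diene carries its chain on the outside and the β-substituent of the dienophile is a slim alkynyl group, so the congested C5–C6 bond forms without the steric penalty of an aryl–aryl coupling at this position.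

Step 6
Reactants: 16; 17 (2-methylprop-1-en-1-yl)magnesium bromide
Product: 19 tert-butyl{[2,2-dimethyl-6-(3-methylbut-2-en-1-yl)-5-[(trimethylsilyl)ethynyl]-2H-chromen-7-yl]oxy}dimethylsilane, via 5-[(tert-butyldimethylsilyl)oxy]-2-(1-hydroxy-3-methylbut-2-en-1-yl)-4-(3-methylbut-2-en-1-yl)-3-[(trimethylsilyl)ethynyl]phenol 18 (not isolated)
Conditions: 17 (3 equiv), THF, −78 → 0 °C; aq. NH4Cl; then PPTS (10 mol %), 4 Å MS, CH2Cl2, rt
Reagents that add atoms: (2-methylprop-1-en-1-yl)magnesium bromide (17), CC(C)=C[Mg]Br
Why: 1,2-Addition of the alkenyl Grignard reagent to the salicylaldehyde (the first equivalent is consumed by the phenol) and mild acid-catalysed cyclodehydration of the ortho-hydroxybenzyl allylic alcohol through the ortho-quinone methide, which closes the pyran ring by oxa-6π electrocyclisation; only the C8a–OH is free and ortho, so closure is unambiguous, and the silylated C7 oxygen cannot add to the prenyl group.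

Step 7
Reactants: 19
Product: 20 5-ethynyl-2,2-dimethyl-6-(3-methylbut-2-en-1-yl)-2H-chromen-7-ol
Conditions: TBAF (2.5 equiv), THF, 0 °C → rt; aq. NH4Cl
Reagents that add atoms: none
Why: Fluoride cleaves the aryl silyl ether and the alkynyl C–Si bond in one operation under non-acidic conditions that leave the 2H-chromene and the prenyl group untouched.

Step 8
Reactants: 20; 21 4-iodobenzene-1,3-diol (4-iodoresorcinol, 1.3 equiv)
Product: 23 Cathafuran C, 5-(6-hydroxybenzofuran-2-yl)-2,2-dimethyl-6-(3-methylbut-2-en-1-yl)-2H-chromen-7-ol, via 4-{[7-hydroxy-2,2-dimethyl-6-(3-methylbut-2-en-1-yl)-2H-chromen-5-yl]ethynyl}benzene-1,3-diol 22 (not isolated)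
Conditions: Pd(PPh3)2Cl2 (5 mol %), CuI (5 mol %), Et3N/DMF, degassed, slow addition of 20, rt → 70 °C
Reagents that add atoms: 4-iodobenzene-1,3-diol (21), Oc1ccc(I)c(O)c1
Why: Domino Sonogashira coupling/5-endo-dig cycloisomerisation (heteroannulation of an ortho-iodophenol with a terminal alkyne): after alkynylation at C–I, the ortho hydroxyl adds to the metal-activated alkyne and closes the furan ring, the para hydroxyl becomes the 6-OH, and the chromene C7–OH is not ortho to the alkyne and cannot compete.

**Compound list**
1 | methyl acetoacetate | COC(=O)CC(C)=O | starting material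
2 | 1-bromo-3-methylbut-2-ene (prenyl bromide) | CC(C)=CCBr | starting material
3 | sodium lithium dianion of methyl acetoacetate | COC(=O)[CH-]C(=O)[CH2-].[Na+].[Li+] | intermediate (not isolated)
4 | methyl 7-methyl-3-oxooct-6-enoate | COC(=O)CC(=O)CCC=C(C)C | intermediate
5 | tert-butyldimethylsilyl trifluoromethanesulfonate | CC(C)(C)[Si](C)(C)OS(=O)(=O)C(F)(F)F | starting material
6 | methyl 3-[(tert-butyldimethylsilyl)oxy]-7-methylocta-2,6-dienoate (E/Z mixture) | COC(=O)C=C(CCC=C(C)C)O[Si](C)(C)C(C)(C)C | intermediate
7 | chlorotrimethylsilane | C[Si](C)(C)Cl | starting material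
8 | lithium dienolate of 6 | COC([O-])=CC(O[Si](C)(C)C(C)(C)C)=CCC=C(C)C.[Li+] | intermediate (not isolated)
9 | tert-butyl{[(3Z)-1-methoxy-7-methyl-1-[(trimethylsilyl)oxy]octa-1,3,6-trien-3-yl]oxy}dimethylsilane | COC(O[Si](C)(C)C)=C/C(O[Si](C)(C)C(C)(C)C)=C/CC=C(C)C | intermediate
10 | 1,4-bis(trimethylsilyl)buta-1,3-diyne | C[Si](C)(C)C#CC#C[Si](C)(C)C | starting material
11 | N,N-dimethylformamide | CN(C)C=O | starting material
12 | [4-(trimethylsilyl)buta-1,3-diyn-1-yl]lithium | [Li]C#CC#C[Si](C)(C)C | intermediate (not isolated)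
13 | 5-(trimethylsilyl)penta-2,4-diynal | O=CC#CC#C[Si](C)(C)C | intermediate
14 | 4-[(tert-butyldimethylsilyl)oxy]-6-methoxy-3-(3-methylbut-2-en-1-yl)-6-[(trimethylsilyl)oxy]-2-[(trimethylsilyl)ethynyl]cyclohexa-1,4-diene-1-carbaldehyde (racemic, diastereomer mixture) | COC1(O[Si](C)(C)C)C=C(O[Si](C)(C)C(C)(C)C)C(CC=C(C)C)C(C#C[Si](C)(C)C)=C1C=O | intermediate (not isolated)
15 | 4-[(tert-butyldimethylsilyl)oxy]-5-(3-methylbut-2-en-1-yl)-2-[(trimethylsilyl)oxy]-6-[(trimethylsilyl)ethynyl]benzaldehyde | O=Cc1c(O[Si](C)(C)C)cc(O[Si](C)(C)C(C)(C)C)c(CC=C(C)C)c1C#C[Si](C)(C)C | intermediate (not isolated)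
16 | 4-[(tert-butyldimethylsilyl)oxy]-2-hydroxy-5-(3-methylbut-2-en-1-yl)-6-[(trimethylsilyl)ethynyl]benzaldehyde | O=Cc1c(O)cc(O[Si](C)(C)C(C)(C)C)c(CC=C(C)C)c1C#C[Si](C)(C)C | intermediate
17 | (2-methylprop-1-en-1-yl)magnesium bromide | CC(C)=C[Mg]Br | starting material
18 | 5-[(tert-butyldimethylsilyl)oxy]-2-(1-hydroxy-3-methylbut-2-en-1-yl)-4-(3-methylbut-2-en-1-yl)-3-[(trimethylsilyl)ethynyl]phenol (racemic) | CC(C)=CC(O)c1c(O)cc(O[Si](C)(C)C(C)(C)C)c(CC=C(C)C)c1C#C[Si](C)(C)C | intermediate (not isolated)
19 | tert-butyl{[2,2-dimethyl-6-(3-methylbut-2-en-1-yl)-5-[(trimethylsilyl)ethynyl]-2H-chromen-7-yl]oxy}dimethylsilane | CC1(C)C=Cc2c(C#C[Si](C)(C)C)c(CC=C(C)C)c(O[Si](C)(C)C(C)(C)C)cc2O1 | intermediate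
20 | 5-ethynyl-2,2-dimethyl-6-(3-methylbut-2-en-1-yl)-2H-chromen-7-ol | CC1(C)C=Cc2c(C#C)c(CC=C(C)C)c(O)cc2O1 | intermediate
21 | 4-iodobenzene-1,3-diol | Oc1ccc(I)c(O)c1 | starting material
22 | 4-{[7-hydroxy-2,2-dimethyl-6-(3-methylbut-2-en-1-yl)-2H-chromen-5-yl]ethynyl}benzene-1,3-diol | CC1(C)C=Cc2c(C#Cc3ccc(O)cc3O)c(CC=C(C)C)c(O)cc2O1 | intermediate (not isolated)
23 | Cathafuran C | CC(C)=CCc1c(O)cc2c(c1-c1cc3ccc(O)cc3o1)C=CC(C)(C)O2 | target

**Totals**
Total steps: 8.
Longest linear sequence: 7 (steps 1, 2, 3, 5, 6, 7, 8); step 4 is a one-step side branch.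

**Steps most likely to fail, with fallbacks**

Step 5 (benzannulation). The very nucleophilic diene may attack the aldehyde carbonyl (aldol-type addition or hetero-cycloaddition) instead of the triple bond. The diynal may also oligomerise on warming, or the silyl enol ether may be lost before aromatisation. The fallback removes the aldehyde from the cycloaddition and sets out from 10. The acetylide 12 would be quenched with methyl chloroformate to give methyl 5-(trimethylsilyl)penta-2,4-diynoate F1. Thermal Diels–Alder reaction of F1 with 9 (PhMe, 110 °C), aromatisation and the same mild acid work-up should give methyl 4-[(tert-butyldimethylsilyl)oxy]-2-hydroxy-5-(3-methylbut-2-en-1-yl)-6-[(trimethylsilyl)ethynyl]benzoate F2. DIBAL-H (CH2Cl2, −78 → 0 °C) would reduce the ester to 5-[(tert-butyldimethylsilyl)oxy]-2-(hydroxymethyl)-4-(3-methylbut-2-en-1-yl)-3-[(trimethylsilyl)ethynyl]phenol F3, and MnO2 (CH2Cl2, rt) would oxidise the benzylic alcohol, which returns to the route at 16.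

Step 6 (pyran ring). Addition to the chelated, doubly ortho-substituted aldehyde phenoxide may be sluggish. Acid treatment of the carbinol may also lead to elimination or to oligomerisation of the quinone methide. The fallback generates the quinone methide under anionic, acid-free conditions and sets out from 16. Boc2O with DMAP and i-Pr2NEt (CH2Cl2) would give tert-butyl {5-[(tert-butyldimethylsilyl)oxy]-2-formyl-4-(3-methylbut-2-en-1-yl)-3-[(trimethylsilyl)ethynyl]phenyl} carbonate F4. Addition of 17 (1.05 equiv, THF, −78 °C → rt) to the now non-chelated aldehyde would trigger carbonate transfer to the new alkoxide and expulsion of tert-butyl carbonate. The ortho-quinone methide so formed should electrocyclise directly, which returns to the route at 19.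

Step 8 (furan ring). Oxidative homocoupling of the terminal alkyne, slow coupling of the electron-rich unprotected iodophenol, or incomplete 5-endo closure of the hindered diaryl alkyne may erode the last step. The fallback separates coupling from cyclisation and keeps free phenols out of the palladium step; it sets out from 19. K2CO3 (0.2 equiv, MeOH/THF, 0 °C) would remove only the alkynyl silyl group to give tert-butyl{[5-ethynyl-2,2-dimethyl-6-(3-methylbut-2-en-1-yl)-2H-chromen-7-yl]oxy}dimethylsilane F5. Sonogashira coupling of F5 (Pd(PPh3)2Cl2, CuI, Et3N, THF, rt) with [(4-iodo-1,3-phenylene)bis(oxy)]bis(tert-butyldimethylsilane) F6, made from 21 with TBSCl and imidazole, should give the tris-silylated diaryl alkyne tert-butyl{[5-({2,4-bis[(tert-butyldimethylsilyl)oxy]phenyl}ethynyl)-2,2-dimethyl-6-(3-methylbut-2-en-1-yl)-2H-chromen-7-yl]oxy}dimethylsilane F7. TBAF (THF, 65 °C) would then remove all three silyl groups and drive the 5-endo-dig addition of the ortho phenoxide to the alkyne, which returns to the route at 23.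

**Further compounds**
F1 | step 5 | methyl 5-(trimethylsilyl)penta-2,4-diynoate | COC(=O)C#CC#C[Si](C)(C)C
F2 | step 5 | methyl 4-[(tert-butyldimethylsilyl)oxy]-2-hydroxy-5-(3-methylbut-2-en-1-yl)-6-[(trimethylsilyl)ethynyl]benzoate | COC(=O)c1c(O)cc(O[Si](C)(C)C(C)(C)C)c(CC=C(C)C)c1C#C[Si](C)(C)C
F3 | step 5 | 5-[(tert-butyldimethylsilyl)oxy]-2-(hydroxymethyl)-4-(3-methylbut-2-en-1-yl)-3-[(trimethylsilyl)ethynyl]phenol | OCc1c(O)cc(O[Si](C)(C)C(C)(C)C)c(CC=C(C)C)c1C#C[Si](C)(C)C
F4 | step 6 | tert-butyl {5-[(tert-butyldimethylsilyl)oxy]-2-formyl-4-(3-methylbut-2-en-1-yl)-3-[(trimethylsilyl)ethynyl]phenyl} carbonate | CC(C)(C)OC(=O)Oc1cc(O[Si](C)(C)C(C)(C)C)c(CC=C(C)C)c(C#C[Si](C)(C)C)c1C=O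
F5 | step 8 | tert-butyl{[5-ethynyl-2,2-dimethyl-6-(3-methylbut-2-en-1-yl)-2H-chromen-7-yl]oxy}dimethylsilane | CC1(C)C=Cc2c(C#C)c(CC=C(C)C)c(O[Si](C)(C)C(C)(C)C)cc2O1
F6 | step 8 | [(4-iodo-1,3-phenylene)bis(oxy)]bis(tert-butyldimethylsilane) | CC(C)(C)[Si](C)(C)Oc1ccc(I)c(O[Si](C)(C)C(C)(C)C)c1
F7 | step 8 | tert-butyl{[5-({2,4-bis[(tert-butyldimethylsilyl)oxy]phenyl}ethynyl)-2,2-dimethyl-6-(3-methylbut-2-en-1-yl)-2H-chromen-7-yl]oxy}dimethylsilane | CC1(C)C=Cc2c(C#Cc3ccc(O[Si](C)(C)C(C)(C)C)cc3O[Si](C)(C)C(C)(C)C)c(CC=C(C)C)c(O[Si](C)(C)C(C)(C)C)cc2O1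
A1 | direct plan | 7-(methoxymethoxy)-2,2-dimethyl-6-(3-methylbut-2-en-1-yl)-4-oxochroman-5-yl trifluoromethanesulfonate | CC1(C)CC(=O)c2c(OS(=O)(=O)C(F)(F)F)c(CC=C(C)C)c(OCOC)cc2O1
A2 | direct plan | 2-[6-(methoxymethoxy)benzofuran-2-yl]-4,4,5,5-tetramethyl-1,3,2-dioxaborolane | COCOc1ccc2cc(B3OC(C)(C)C(C)(C)O3)oc2c1
A3 | direct plan | 5-[6-(methoxymethoxy)benzofuran-2-yl]-7-(methoxymethoxy)-2,2-dimethyl-6-(3-methylbut-2-en-1-yl)chroman-4-one | CC1(C)CC(=O)c2c(-c3cc4ccc(OCOC)cc4o3)c(CC=C(C)C)c(OCOC)cc2O1
A4 | direct plan | 6-(methoxymethoxy)-2-[7-(methoxymethoxy)-2,2-dimethyl-6-(3-methylbut-2-en-1-yl)-2H-chromen-5-yl]benzofuran | CC1(C)C=Cc2c(-c3cc4ccc(OCOC)cc4o3)c(CC=C(C)C)c(OCOC)cc2O1
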